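The ratio I follow through these flasks is the radicals released during the run, counted as a fraction of the radical scavenger charged.

all flasks: free monomer 2.1 M; radical scavenger 10 mM; time 8.0 s

| run | initiator |
|---|---|
| north-west | 50 mM |
| north-east | 100 mM |
| east | 200 mM |
| north | 400 mM |
| south-east | 800 mM |

    initiator → 2 initiating radical (k1 = 0.00901 /s)
    free monomer + initiating radical → growing radical + monomer in chains (k2 = 41200 /M/s)
    free monomer + growing radical → monomer in chains + growing radical, rate k3*[growing radical]*[free monomer] (k3 = 3520 /M/s)
    2 growing radical → dead chain (k4 = 1.8 × 10⁶ /M/s)
    growing radical + radical scavenger → ended chains (k5 = 1.81 × 10⁸ /M/s)
    monomer in chains → over-reaction product (k6 = 0.107 /s)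

* share of monomer in chains in all that became monomer in chains or over-reaction product for north-west, north-east, east, north, south-east, in this order
* the shape of the row from first to last (falls, then rises / falls all the way / rises all the way / rises, then falls / hardly changes)

- a doubled species enters its step squared and goes two at a time
- "hardly changes" means that all values lie within two and a half points (for a concentration: within two and a half percent of the largest)
- run time (north-west): 8.0 s

1. The initiator decays first order, so its rate integrates in closed form: by the end 6.95 % of each charge has gone, and every turn gives two initiating radicals. Adding monomer returns the growing radical, so its rival for the radical is the pair step: in north-west at the charge, with growing radical held where removal by scavenger balances release, the scavenger takes a growing radical at 1.81 × 10⁶ /s and the pair step at 0.00179 /s, far slower, so during this induction period I count one scavenger per radical.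

2. Twice the initiator charge, times that fraction, over the scavenger charge comes to 0.695 in north-west; this scavenger load, the radicals released by the end per scavenger charged, means that scavenger outlasts the run where it stays below one. The load stands below one in north-west, and it doubles along the row to 1.39, 2.78, 5.56 and 11.1, above one from north-east on.

3. One number separates the flasks but cannot give the row, so I add the over-reaction. A steady feed with first-order loss keeps the share one minus e to the minus y, over y, where y is the constant of step six times the feeding time. North-west feeds throughout, so y is 0.856 and the share 67.2 %. Above one I take the feed as flat and starting at the run time over the load, which gives y of 0.241 and 88.9 % in north-east, but y of 0.779 and 69.5 % in south-east, so I commit to a rise and then a fall.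

4. The forecast gives 66.9 %, 87.2 %, 74.5 %, 67.5 % and 63.5 %, with the shape rises, then falls; of the fresh chain monomer it says “earlier breakthrough and faster propagation leave it more time to over-react”. We share the shape, but my south-east figure stands above its 63.5 %.

5. The simulation gives 66.9 %, 87.4 %, 74.4 %, 67.3 % and 62.4 %, with the shape rises, then falls. In north-west 30 % of the radical scavenger stands after 8.00 s, and one minus the load is 30.5 %. In north-east, at a load of 1.39, 0 % of the scavenger is left at the same time. The row's turn reads at 78 mM of initiator, where the load comes to 1.08.

(All constants were drawn at random within sensible limits; the rest is arithmetic.)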